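A direct plan would take the ring system ready-made from the labdane diol sclareol A1 and only edit functional groups.
It would turn the tertiary vinyl carbinol into the primary 13E allylic isobutyrate A2 by an allyl-transposing esterification, dehydrate the 8-ol to the exocyclic alkene A3, shift that alkene into the ring to give the Δ7 isomer A4 and oxidise the C17 methyl group to the acid.
Its weakest step would be the allyl-transposing esterification: the 13E geometry is created there with nothing in the substrate to enforce it, by a catalytic process without close precedent.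
Next would come the dehydration and the isomerisation: two steps and two separations of regioisomers would be spent only on placing one double bond at C7.
Last would be the selenium dioxide oxidation: on the most valuable intermediate it would have to pick the C17 methyl group out of the allylic positions of two trisubstituted alkenes.

**Plan of the new route**
The retrosynthesis cuts C9–C10 (closure of ring B), then C8=C9 (Horner–Wadsworth–Emmons olefination that puts C11 cis to the ester, with an aldehyde cut from geranyl isobutyrate that brings C9 and C11–C16), then C7=C8 of an enoate precursor.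
Ring A is bought as the achiral aldehyde β-homocyclocitral; ring B is closed in the penultimate step by an acid-induced cation–olefin cyclisation that ends on a 2-(alkoxycarbonyl)allylsilane.
The enabling feature is the C7(H)=C8(CO2H)–C9(H)(chain) unit of ring B next to quaternary C10: it is what an allylsilane C7(Si)–C8(CO2R)=C9 leaves when C9 attacks a C10 cation, and ring A (gem-dimethyl C4, methyl-bearing C10) is the trimethylcyclohexene whose protonation gives that cation.
One silicon-bearing stereocentre (C7, set by catalysis and lost in the key step) should dictate C9 and C10 and, through reversible protonation, C5.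
No alkene is made by allylic transposition (13E is bought with geranyl isobutyrate), no double bond is moved (silicon marks C7=C8), and C17 enters at the acid oxidation level.

Key step: step 7

Remark: locants C1–C20 are the labdane locants of the target.
Assumption: the facial sense of the copper catalyst in step 2 is not predicted here; the ligand enantiomer that gives the 3R silane 5 is meant, because the chair analysis of step 7 requires R at the silicon-bearing carbon.

Step 1
Reactants: 1 β-homocyclocitral, 2-(2,6,6-trimethylcyclohex-1-en-1-yl)acetaldehyde; 2 allyl (triphenylphosphoranylidene)acetate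
Product: 3 allyl (2E)-4-(2,6,6-trimethylcyclohex-1-en-1-yl)but-2-enoate
Conditions: 2 (1.1 equiv), CH2Cl2, 0 → 23 °C
Reagents that add atoms: allyl (triphenylphosphoranylidene)acetate (2), C=CCOC(=O)C=P(c1ccccc1)(c1ccccc1)c1ccccc1
Why: Wittig olefination with a stabilised ylide should give the E enoate under neutral conditions, so the β,γ-unsaturated aldehyde is not enolised and the ring alkene stays tetrasubstituted; no stereocentre is formed.

Step 2
Reactants: 3 allyl (2E)-4-(2,6,6-trimethylcyclohex-1-en-1-yl)but-2-enoate; 4 2-[dimethyl(phenyl)silyl]-4,4,5,5-tetramethyl-1,3,2-dioxaborolane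
Product: 5 allyl (3R)-3-[dimethyl(phenyl)silyl]-4-(2,6,6-trimethylcyclohex-1-en-1-yl)butanoate
Conditions: CuCl (5 mol %), enantiopure imidazolinium tetrafluoroborate as carbene precursor (5.5 mol %), NaOtBu (11 mol %), 4 (1.1 equiv), THF, −78 °C; aqueous NH4Cl work-up
Reagents that add atoms: 2-[dimethyl(phenyl)silyl]-4,4,5,5-tetramethyl-1,3,2-dioxaborolane (4), C[Si](C)(c1ccccc1)B1OC(C)(C)C(C)(C)O1
Why: Copper-catalysed enantioselective conjugate silyl addition (silicon passes from boron to the carbene–copper centre and adds 1,4 to the acyclic E enoate), in which the chiral carbene ligand selects the alkene face and so sets the silicon-bearing carbon as R, while the low temperature and catalytic base should spare the acidic C6 hydrogens.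

Step 3
Reactants: 5 allyl (3R)-3-[dimethyl(phenyl)silyl]-4-(2,6,6-trimethylcyclohex-1-en-1-yl)butanoate; 6 diphenyl phosphorochloridite
Product: 8 allyl (3R)-2-(diphenoxyphosphoryl)-3-[dimethyl(phenyl)silyl]-4-(2,6,6-trimethylcyclohex-1-en-1-yl)butanoate (mixture at C2), via phosphonite 7 (not isolated)
Conditions: LiN(iPr)2 (1.05 equiv), THF, −78 °C; transfer into 6 (1.2 equiv), THF, −78 → 0 °C; then tBuOOH (1.5 equiv), 0 °C
Reagents that add atoms: diphenyl phosphorochloridite (6), ClP(Oc1ccccc1)Oc1ccccc1; tert-butyl hydroperoxide, CC(C)(C)OO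
Why: C-phosphinylation of the ester lithium enolate with a chloride of trivalent phosphorus (which attacks carbon where a chlorophosphate would attack oxygen) followed by oxidation to the diaryl phosphonate; the new C2 centre forms as a mixture that is erased in step 6 and the silicon-bearing centre is not touched.

Step 4
Reactants: 9 geranyl isobutyrate, (2E)-3,7-dimethylocta-2,6-dien-1-yl 2-methylpropanoate
Product: 10 (2E)-5-(3,3-dimethyloxiran-2-yl)-3-methylpent-2-en-1-yl 2-methylpropanoate (racemic)
Conditions: mCPBA (1.0 equiv), NaHCO3, CH2Cl2, −20 → 0 °C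
Reagents that add atoms: 3-chloroperbenzoic acid, OOC(=O)c1cccc(Cl)c1
Why: Prilezhaev epoxidation should take the distal alkene because the other one is deactivated by its allylic acyloxy group; the epoxide stereocentre is racemic and is cut away in step 5.

Step 5
Reactants: 10 (2E)-5-(3,3-dimethyloxiran-2-yl)-3-methylpent-2-en-1-yl 2-methylpropanoate
Product: 11 (2E)-3-methyl-6-oxohex-2-en-1-yl 2-methylpropanoate
Conditions: H5IO6 (1.1 equiv), THF–H2O, 0 °C
Reagents that add atoms: none
Why: Periodic acid opens the epoxide (water enters at the tertiary carbon and leaves with acetone) and cleaves the resulting glycol (Malaprade-type cleavage) to the aldehyde without touching the E alkene or the ester; no stereocentre remains.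

Step 6
Reactants: 8 allyl (3R)-2-(diphenoxyphosphoryl)-3-[dimethyl(phenyl)silyl]-4-(2,6,6-trimethylcyclohex-1-en-1-yl)butanoate; 11 (2E)-3-methyl-6-oxohex-2-en-1-yl 2-methylpropanoate
Product: 12 allyl (2E,6E)-2-{(1R)-1-[dimethyl(phenyl)silyl]-2-(2,6,6-trimethylcyclohex-1-en-1-yl)ethyl}-6-methyl-8-[(2-methylpropanoyl)oxy]octa-2,6-dienoate
Conditions: NaH (1.05 equiv), THF, 0 °C; then 11 (1.1 equiv), −78 → −20 °C
Reagents that add atoms: aldehyde 11, O=CCC/C(C)=C/COC(=O)C(C)C
Why: Horner–Wadsworth–Emmons olefination with a diaryl phosphonate, whose fast, kinetically controlled elimination should place the aldehyde chain cis to the ester and trans to the silicon-bearing carbon (2E by the sequence rule only because silicon outranks oxygen); no stereocentre is formed and the silicon centre is kept.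

Step 7
Reactants: 12 allyl (2E,6E)-2-{(1R)-1-[dimethyl(phenyl)silyl]-2-(2,6,6-trimethylcyclohex-1-en-1-yl)ethyl}-6-methyl-8-[(2-methylpropanoyl)oxy]octa-2,6-dienoate
Product: 13 allyl (5S,9R,10S,13E)-15-[(2-methylpropanoyl)oxy]labda-7,13-dien-17-oate
Conditions: TfOH (1.5 equiv), CH2Cl2 (0.01 M), −78 °C, 15 min; Et3N, then aqueous NaHCO3
Reagents that add atoms: none
Why: Protonation of the tetrasubstituted ring alkene (the most basic π bond; the Δ13 alkene is deactivated by its allylic acyloxy group and the allylsilane alkene by the ester) gives the tertiary C10 cation reversibly, C9 of the 2-(alkoxycarbonyl)allylsilane captures it in an anti SE2′ step, and loss of silicon leaves the C7=C8 bond exactly where silicon stood. The step relies on the acid cyclisation of 2,6,6-trimethylcyclohexenyl (β-monocyclic) polyene precursors to trans-fused bicycles and on the allylsilane-terminated cation–olefin cyclisation (intramolecular Hosomi–Sakurai reaction), which is known also for allylsilanes that carry an ester on the central carbon. Ring B closes in the 6-endo-trig mode (C9 onto C10) through a chair that is trans-fused to ring A. C9 is controlled by the alkene geometry (C11, trans to C7, ends equatorial, hence 9α-H) together with the 7R silicon centre, which must stand axial and anti to the incoming C10 and so permits one chair only; C10 follows because ring A stays equatorial on that chair at both C5 and C10, which leaves the C20 methyl axial and anti to the C5 hydrogen (trans-decalin); C5 is set by the proton and should correct itself, since the C5-epimeric cation could close only with C4 of ring A and silicon 1,3-diaxial or with silicon in the alkene plane, and so returns to the alkene by proton loss. The step needs protonation of the ring alkene to outrun ionisation of the allylic isobutyrate and protonation of the phenyl group on silicon, which the deactivated character of the two other alkenes, the low temperature and the short contact time should secure.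

Step 8
Reactants: 13 allyl (5S,9R,10S,13E)-15-[(2-methylpropanoyl)oxy]labda-7,13-dien-17-oate
Product: 14 (5S,9R,10S,13E)-15-[(2-methylpropanoyl)oxy]labda-7,13-dien-17-oic acid (target)
Conditions: Pd(PPh3)4 (5 mol %), morpholine (3 equiv), THF, 0 °C; dilute citric acid work-up
Reagents that add atoms: none
Why: Tsuji–Trost deallylation, in which zerovalent palladium should ionise the unsubstituted allyl ester much faster than the 3,3-disubstituted allylic isobutyrate and morpholine takes up the allyl group; no stereocentre or alkene is touched.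

**Compound list**
1 | β-homocyclocitral, 2-(2,6,6-trimethylcyclohex-1-en-1-yl)acetaldehyde | O=CCC1=C(C)CCCC1(C)C | starting material
2 | allyl (triphenylphosphoranylidene)acetate | C=CCOC(=O)C=P(c1ccccc1)(c1ccccc1)c1ccccc1 | starting material
3 | allyl (2E)-4-(2,6,6-trimethylcyclohex-1-en-1-yl)but-2-enoate | C=CCOC(=O)/C=C/CC1=C(C)CCCC1(C)C | intermediate
4 | 2-[dimethyl(phenyl)silyl]-4,4,5,5-tetramethyl-1,3,2-dioxaborolane | C[Si](C)(c1ccccc1)B1OC(C)(C)C(C)(C)O1 | starting material
5 | allyl (3R)-3-[dimethyl(phenyl)silyl]-4-(2,6,6-trimethylcyclohex-1-en-1-yl)butanoate | C=CCOC(=O)C[C@@H](CC1=C(C)CCCC1(C)C)[Si](C)(C)c1ccccc1 | intermediate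
6 | diphenyl phosphorochloridite | ClP(Oc1ccccc1)Oc1ccccc1 | starting material
7 | allyl (3R)-2-(diphenoxyphosphanyl)-3-[dimethyl(phenyl)silyl]-4-(2,6,6-trimethylcyclohex-1-en-1-yl)butanoate (mixture at C2), not isolated | C=CCOC(=O)C(P(Oc1ccccc1)Oc1ccccc1)[C@@H](CC1=C(C)CCCC1(C)C)[Si](C)(C)c1ccccc1 | intermediate
8 | allyl (3R)-2-(diphenoxyphosphoryl)-3-[dimethyl(phenyl)silyl]-4-(2,6,6-trimethylcyclohex-1-en-1-yl)butanoate (mixture at C2) | C=CCOC(=O)C(P(=O)(Oc1ccccc1)Oc1ccccc1)[C@@H](CC1=C(C)CCCC1(C)C)[Si](C)(C)c1ccccc1 | intermediate
9 | geranyl isobutyrate, (2E)-3,7-dimethylocta-2,6-dien-1-yl 2-methylpropanoate | CC(C)=CCC/C(C)=C/COC(=O)C(C)C | starting material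
10 | (2E)-5-(3,3-dimethyloxiran-2-yl)-3-methylpent-2-en-1-yl 2-methylpropanoate (racemic) | CC1(C)OC1CC/C(C)=C/COC(=O)C(C)C | intermediate
11 | (2E)-3-methyl-6-oxohex-2-en-1-yl 2-methylpropanoate | O=CCC/C(C)=C/COC(=O)C(C)C | intermediate
12 | allyl (2E,6E)-2-{(1R)-1-[dimethyl(phenyl)silyl]-2-(2,6,6-trimethylcyclohex-1-en-1-yl)ethyl}-6-methyl-8-[(2-methylpropanoyl)oxy]octa-2,6-dienoate | C=CCOC(=O)/C(=C\CC/C(C)=C/COC(=O)C(C)C)[C@@H](CC1=C(C)CCCC1(C)C)[Si](C)(C)c1ccccc1 | intermediate
13 | allyl (5S,9R,10S,13E)-15-[(2-methylpropanoyl)oxy]labda-7,13-dien-17-oate | C/C(=C\COC(=O)C(C)C)CC[C@H]1C(C(=O)OCC=C)=CC[C@H]2C(C)(C)CCC[C@]12C | intermediate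
14 | (5S,9R,10S,13E)-15-[(2-methylpropanoyl)oxy]labda-7,13-dien-17-oic acid | C/C(=C\COC(=O)C(C)C)CC[C@H]1C(C(=O)O)=CC[C@H]2C(C)(C)CCC[C@]12C | target

Total step count: 8. Longest linear sequence: 6 steps (steps 1, 2, 3, 6, 7, 8).

**Steps most likely to fail**

Step 7. The acid may ionise the allylic isobutyrate, scramble the Δ13 alkene or remove silicon by protonation at C9 faster than the C10 cation is captured. The fallback sets out from 8 and returns at 13; it carries the side chain through the acid step as a conjugated ester, which has no ionisable allylic C–O bond and a deactivated alkene. Phosphonate 8 would be condensed as in step 6 with ethyl (2E)-3-methyl-6-oxohex-2-enoate F1 (from ethyl geranate by ozonolysis of the electron-rich distal alkene: O3, CH2Cl2, −78 °C, then Me2S). This would give 1-allyl 8-ethyl (2E,6E)-2-{(1R)-1-[dimethyl(phenyl)silyl]-2-(2,6,6-trimethylcyclohex-1-en-1-yl)ethyl}-6-methylocta-2,6-dienedioate F2, which would be cyclised as in step 7 to 17-allyl 15-ethyl (5S,9R,10S,13E)-labda-7,13-diene-15,17-dioate F3. The less hindered C15 ester would then be reduced with iBu2AlH (CH2Cl2, −78 °C) to allyl (5S,9R,10S,13E)-15-hydroxylabda-7,13-dien-17-oate F4, and acylation with isobutyryl chloride and pyridine would give 13.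

Step 6. The crowded phosphonate anion may add slowly, and the kinetic preference that puts the ester and the C9 chain cis may erode. The fallback sets out from 5 and 11 and returns at 12; it reads the alkene geometry from an aldol configuration and not from the phosphonate. The lithium enolate of 5 (LiN(iPr)2, THF–HMPA, −78 °C) would add to 11 to give allyl (2,3-syn)-2-{(1R)-1-[dimethyl(phenyl)silyl]-2-(2,6,6-trimethylcyclohex-1-en-1-yl)ethyl}-3-hydroxy-6-methyl-8-[(2-methylpropanoyl)oxy]oct-6-enoate F5 (one syn isomer is drawn; either serves). Its stereospecific syn dehydration (dicyclohexylcarbodiimide, CuCl, toluene, 80 °C) would give 12.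

Step 3. The enolate may attack phosphorus through oxygen, or the more acidic product may quench unreacted enolate. The fallback sets out from 1 and returns at 8; it puts phosphorus in place before silicon. Knoevenagel condensation of 1 with allyl (diphenoxyphosphoryl)acetate F6 (from diphenyl phosphite, allyl bromoacetate and Et3N) under TiCl4 and N-methylmorpholine (THF, 0 °C) would give allyl (2E)-2-(diphenoxyphosphoryl)-4-(2,6,6-trimethylcyclohex-1-en-1-yl)but-2-enoate F7. The copper-catalysed silyl addition of step 2 applied to F7 would then give 8 directly.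

**Further compounds**
F1 | step 7 | ethyl (2E)-3-methyl-6-oxohex-2-enoate | CCOC(=O)/C=C(\C)CCC=O
F2 | step 7 | 1-allyl 8-ethyl (2E,6E)-2-{(1R)-1-[dimethyl(phenyl)silyl]-2-(2,6,6-trimethylcyclohex-1-en-1-yl)ethyl}-6-methylocta-2,6-dienedioate | C=CCOC(=O)/C(=C\CC/C(C)=C/C(=O)OCC)[C@@H](CC1=C(C)CCCC1(C)C)[Si](C)(C)c1ccccc1
F3 | step 7 | 17-allyl 15-ethyl (5S,9R,10S,13E)-labda-7,13-diene-15,17-dioate | CCOC(=O)/C=C(\C)CC[C@H]1C(C(=O)OCC=C)=CC[C@H]2C(C)(C)CCC[C@]12C
F4 | step 7 | allyl (5S,9R,10S,13E)-15-hydroxylabda-7,13-dien-17-oate | OC/C=C(\C)CC[C@H]1C(C(=O)OCC=C)=CC[C@H]2C(C)(C)CCC[C@]12C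
F5 | step 6 | allyl (2,3-syn,6E)-2-{(1R)-1-[dimethyl(phenyl)silyl]-2-(2,6,6-trimethylcyclohex-1-en-1-yl)ethyl}-3-hydroxy-6-methyl-8-[(2-methylpropanoyl)oxy]oct-6-enoate | C=CCOC(=O)[C@H]([C@H](O)CC/C(C)=C/COC(=O)C(C)C)[C@@H](CC1=C(C)CCCC1(C)C)[Si](C)(C)c1ccccc1
F6 | step 3 | allyl (diphenoxyphosphoryl)acetate | C=CCOC(=O)CP(=O)(Oc1ccccc1)Oc1ccccc1
F7 | step 3 | allyl (2E)-2-(diphenoxyphosphoryl)-4-(2,6,6-trimethylcyclohex-1-en-1-yl)but-2-enoate | C=CCOC(=O)/C(=C\CC1=C(C)CCCC1(C)C)P(=O)(Oc1ccccc1)Oc1ccccc1
A1 | direct plan | (−)-sclareol, (13R)-labd-14-ene-8α,13-diol | C=C[C@](C)(O)CC[C@H]1[C@](C)(O)CC[C@H]2C(C)(C)CCC[C@]12C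
A2 | direct plan | (13E)-8α-hydroxylabd-13-en-15-yl isobutyrate | C/C(=C\COC(=O)C(C)C)CC[C@H]1[C@](C)(O)CC[C@H]2C(C)(C)CCC[C@]12C
A3 | direct plan | (13E)-labda-8(17),13-dien-15-yl isobutyrate | C/C(=C\COC(=O)C(C)C)CC[C@H]1C(=C)CC[C@H]2C(C)(C)CCC[C@]12C
A4 | direct plan | (13E)-labda-7,13-dien-15-yl isobutyrate | C/C(=C\COC(=O)C(C)C)CC[C@H]1C(C)=CC[C@H]2C(C)(C)CCC[C@]12C
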